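**Strategy**

In the guaianolide half (guaianolide numbering) the lactone oxygen on C8 and the sp2 carbon C5 lie 1,4 across the seven-membered ring; they are read as the trace of a furan oxygen that once bridged C5 and C8. The key step is an intramolecular (4+3) cycloaddition: a 2-(silylmethyl)allyl cation (C9–C10–C1), generated from an allylic alcohol at the end of a (Z)-alkenyl tether, adds across the furan (C5–C8), forming C1–C5 and C8–C9 at once and both carbocycles as an 8-oxabicyclo[3.2.1]octene. Acid later opens the bridge at C5, giving the cyclopentadiene and the lactone; a Diels–Alder union with the separately made 1,10-seco-eudesmanolide follows.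

Key step: step 10

Remark (numbering): C1–C15 is guaianolide numbering for the diene half and primed eudesmane numbering is used for the other half; α is the face of the C8–O bond, β that of the C7–C11 bond.

Remark (chemistry): centres that are erased later are carried as epimer mixtures and written without descriptor (the carbinol carbon of 12–14, C11 of 17–21, 41 and 42, C11′ of 32 and 33, C10′ of 38).

**Route**

Step 1
Reactants: 1 2-(furan-3-yl)acetic acid
Product: 2 methyl 2-(furan-3-yl)acetate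
Conditions: MeI, K2CO3, DMF, rt
Reagents that add atoms: iodomethane, CI
Why: SN2 O-alkylation of the carboxylate gives the methyl ester without exposing the furan to acid.

Step 2
Reactants: 2 methyl 2-(furan-3-yl)acetate
Product: 3 methyl 2-[5-(4,4,5,5-tetramethyl-1,3,2-dioxaborolan-2-yl)furan-3-yl]acetate
Conditions: B2pin2, [Ir(OMe)(cod)]2 (1.5 mol %), 4,4'-di-tert-butyl-2,2'-bipyridine, THF, 50 °C
Reagents that add atoms: bis(pinacolato)diboron, CC1(C)OB(OC1(C)C)B1OC(C)(C)C(C)(C)O1
Why: Iridium-catalysed C–H borylation is sterically controlled and should select the α-C–H remote from the side chain, which becomes C5 of the guaiane.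

Step 3
Reactants: 4 (R)-2,2-dimethyl-1,3-dioxolane-4-carbaldehyde; 5 ethyltriphenylphosphonium iodide
Product: 6 (4S)-4-[(1Z)-2-iodoprop-1-en-1-yl]-2,2-dimethyl-1,3-dioxolane
Conditions: 5, n-BuLi, THF, rt; I2, −78 °C; NaN(SiMe3)2, −20 °C; then 4, −78 °C → rt
Reagents that add atoms: iodine, II
Why: The Stork–Zhao olefination (Wittig reaction of an α-iodo ylide) should give the (Z)-vinyl iodide with iodine cis to the dioxolane, and the stereocentre of 4 is not touched.

Step 4
Reactants: 6 (4S)-4-[(1Z)-2-iodoprop-1-en-1-yl]-2,2-dimethyl-1,3-dioxolane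
Product: 7 (2S,3Z)-4-iodopent-3-ene-1,2-diol
Conditions: AcOH/H2O (4:1), 40 °C
Reagents that add atoms: none
Why: Acid-catalysed acetal hydrolysis frees the diol while the vinyl iodide is inert.

Step 5
Reactants: 7 (2S,3Z)-4-iodopent-3-ene-1,2-diol
Product: 8 (2S,3Z)-1,2-bis(tert-butyldimethylsilyloxy)-4-iodopent-3-ene
Conditions: TBSCl (2.5 equiv), imidazole, DMF, rt
Reagents that add atoms: tert-butyldimethylsilyl chloride, CC(C)(C)[Si](C)(C)Cl
Why: Standard silyl ether formation protects both hydroxyls.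

Step 6
Reactants: 8 (2S,3Z)-1,2-bis(tert-butyldimethylsilyloxy)-4-iodopent-3-ene
Product: 9 (2S,3Z)-2-(tert-butyldimethylsilyloxy)-4-iodopent-3-en-1-ol
Conditions: HF·pyridine, pyridine, THF, 0 °C
Reagents that add atoms: none
Why: Selective desilylation: the primary silyl ether is cleaved faster than the hindered secondary one.

Step 7
Reactants: 9 (2S,3Z)-2-(tert-butyldimethylsilyloxy)-4-iodopent-3-en-1-ol
Product: 10 (2S,3Z)-2-(tert-butyldimethylsilyloxy)-4-iodopent-3-enal
Conditions: Dess–Martin periodinane, NaHCO3, CH2Cl2, 0 °C → rt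
Reagents that add atoms: none
Why: Dess–Martin oxidation under buffered, non-basic conditions should avoid epimerisation or conjugation of the β,γ-unsaturated α-silyloxy aldehyde.

Step 8
Reactants: 10 (2S,3Z)-2-(tert-butyldimethylsilyloxy)-4-iodopent-3-enal; 11 (2-bromoprop-2-en-1-yl)trimethylsilane
Product: 12 (4S,5Z)-4-(tert-butyldimethylsilyloxy)-6-iodo-2-[(trimethylsilyl)methyl]hepta-1,5-dien-3-ol
Conditions: 11, Mg, THF; then 10, −78 °C
Reagents that add atoms: none
Why: Grignard addition of the 2-(silylmethyl)vinyl reagent to the aldehyde builds the cation precursor; the new carbinol centre is ionised in step 10, so both epimers are used.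

Step 9
Reactants: 12 (4S,5Z)-4-(tert-butyldimethylsilyloxy)-6-iodo-2-[(trimethylsilyl)methyl]hepta-1,5-dien-3-ol; 3 methyl 2-[5-(4,4,5,5-tetramethyl-1,3,2-dioxaborolan-2-yl)furan-3-yl]acetate
Product: 13 methyl 2-{5-[(2Z,4S)-4-(tert-butyldimethylsilyloxy)-5-hydroxy-6-[(trimethylsilyl)methyl]hepta-2,6-dien-2-yl]furan-3-yl}acetate
Conditions: Pd(dppf)Cl2 (5 mol %), aq. K3PO4, THF, 40 °C
Reagents that add atoms: none
Why: Suzuki–Miyaura coupling joins furan C5 to C4 with retention of the (Z)-alkene geometry.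

Step 10
Reactants: 13 methyl 2-{5-[(2Z,4S)-4-(tert-butyldimethylsilyloxy)-5-hydroxy-6-[(trimethylsilyl)methyl]hepta-2,6-dien-2-yl]furan-3-yl}acetate
Product: 15 methyl 2β-(tert-butyldimethylsilyloxy)-5α,8α-epoxy-13-nor-1βH-guaia-3,6,10(14)-trien-12-oate, via allylic triflate 14 (not isolated)
Conditions: Tf2O, 2,6-lutidine, CH2Cl2, −78 → −40 °C
Reagents that add atoms: none
Why: O-Triflation of the only free hydroxyl gives 14, which ionises to the 2-(trimethylsilylmethyl)allyl cation (C9–C10–C1); C1 attacks the ipso carbon C5 of the furan (5-exo closure of the cyclopentene) to give a spiro oxocarbenium ion, whose C8 is captured by C9 of the resulting allylsilane (intramolecular Hosomi–Sakurai closure of the six-membered oxane ring, which completes the cycloheptene), and loss of the silyl group leaves the C10 exocyclic methylene. The closest known reaction type is the intramolecular (4+3) cycloaddition of 2-(silylmethyl)allyl cations with tethered furans under Tf2O/2,6-lutidine. The rigid (Z)-alkene tether allows only the ring fusion in which C10 and the oxygen bridge are cis on the new cyclopentene, and the C2 silyloxy group, avoiding the C10 substituent, should sit trans to both, so the single C2 centre fixes C1, C5 and C8 in the absolute sense of the target (C8–O α). The step needs ionisation at C1 and not at the silyl-protected, vinylogous furfuryl C2 (secured by triflating the only free OH at −78 °C with a buffering base) and attack at furan C5 and not at C6 (secured by the three-atom tether and the α-reactivity of furans).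

Step 11
Reactants: 15 methyl 2β-(tert-butyldimethylsilyloxy)-5α,8α-epoxy-13-nor-1βH-guaia-3,6,10(14)-trien-12-oate
Product: 16 methyl 2β-(tert-butyldimethylsilyloxy)-5α,8α-epoxy-13-nor-1βH,7αH,10αH-guai-3-en-12-oate
Conditions: 2-nitrobenzenesulfonohydrazide (excess), Et3N, CH2Cl2, rt
Reagents that add atoms: none
Why: Diimide reduction is fastest for strained and unhindered alkenes, so the bridge alkene and the exocyclic methylene should react while the hindered trisubstituted cyclopentene survives; hydrogen is expected on the exo face (side of the oxygen bridge), setting H7 and H10 α.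

Step 12
Reactants: 16 methyl 2β-(tert-butyldimethylsilyloxy)-5α,8α-epoxy-13-nor-1βH,7αH,10αH-guai-3-en-12-oate
Product: 17 methyl 2β-(tert-butyldimethylsilyloxy)-13-(dimethylamino)-5α,8α-epoxy-1βH,7αH,10αH-guai-3-en-12-oate
Conditions: LiN(i-Pr)2, THF, −78 °C; then CH2=NMe2 iodide, −78 °C → rt
Reagents that add atoms: N,N-dimethylmethyleneiminium iodide, C=[N+](C)C.[I-]
Why: Mannich aminomethylation of the ester enolate installs C13 as a masked methylene, which keeps the lactone from acting as a dienophile later; C11 forms as an epimer mixture that is erased in step 28.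

Step 13
Reactants: 17 methyl 2β-(tert-butyldimethylsilyloxy)-13-(dimethylamino)-5α,8α-epoxy-1βH,7αH,10αH-guai-3-en-12-oate
Product: 18 methyl 13-(dimethylamino)-5α,8α-epoxy-2β-hydroxy-1βH,7αH,10αH-guai-3-en-12-oate
Conditions: Bu4NF, AcOH, THF, 0 °C → rt
Reagents that add atoms: none
Why: Fluoride-mediated desilylation frees the C2 hydroxyl, and the acetic acid buffer protects the β-amino ester.

Step 14
Reactants: 18 methyl 13-(dimethylamino)-5α,8α-epoxy-2β-hydroxy-1βH,7αH,10αH-guai-3-en-12-oate
Product: 19 methyl 2α-acetoxy-13-(dimethylamino)-5α,8α-epoxy-1βH,7αH,10αH-guai-3-en-12-oate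
Conditions: PPh3, DIAD, AcOH, toluene, 0 °C → rt
Reagents that add atoms: acetic acid, CC(=O)O
Why: Mitsunobu esterification inverts the secondary allylic carbinol by SN2 attack of acetate, placing the acetoxy group α, cis to the oxygen bridge, as in the target.

Step 15
Reactants: 19 methyl 2α-acetoxy-13-(dimethylamino)-5α,8α-epoxy-1βH,7αH,10αH-guai-3-en-12-oate
Product: 21 2α-acetoxy-13-(dimethylamino)-7αH,8βH,10αH-guaia-1(5),3-dien-12,8-olide, via hydroxy diene ester 20 (not isolated)
Conditions: TsOH (anhydrous, 2.2 equiv), 4 Å MS, CH2Cl2, 0 °C → rt; NaHCO3 work-up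
Reagents that add atoms: none
Why: Acid ionises the tertiary allylic C5–O bond (E1 elimination), loss of H1 from the allyl cation should give the cyclopentadiene, and the freed C8 hydroxyl closes the trans-fused γ-lactone on the ester (acid-catalysed lactonisation), the amine being protected as its ammonium salt.

Step 16
Reactants: 22 (R)-citronellal
Product: 23 (3R)-3,7-dimethyl-2-methylideneoct-6-enal
Conditions: 37 % aq. HCHO, pyrrolidine (10 mol %), EtCO2H (10 mol %), i-PrOH, 45 °C
Reagents that add atoms: formaldehyde, C=O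
Why: Amine-catalysed α-methylenation of the aldehyde (Mannich condensation and elimination) leaves the β-stereocentre, the future C4′, intact.

Step 17
Reactants: 23 (3R)-3,7-dimethyl-2-methylideneoct-6-enal
Product: 24 (1E,4R)-1-iodo-4,8-dimethyl-3-methylidenenona-1,7-diene
Conditions: CHI3, CrCl2, THF, 0 °C → rt
Reagents that add atoms: iodoform, IC(I)I
Why: The Takai olefination converts the aldehyde into the (E)-vinyl iodide.

Step 18
Reactants: 24 (1E,4R)-1-iodo-4,8-dimethyl-3-methylidenenona-1,7-diene; 25 methyl bromoacetate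
Product: 26 methyl (3E,6R)-6,10-dimethyl-5-methylideneundeca-3,9-dienoate
Conditions: 25, Zn, THF, rt; then 24, Pd(PPh3)4 (5 mol %), THF, 40 °C
Reagents that add atoms: none
Why: Palladium-catalysed cross-coupling of the Reformatsky reagent (Negishi type) with the vinyl iodide retains the (E)-geometry and gives the β,γ-unsaturated ester.

Step 19
Reactants: 26 methyl (3E,6R)-6,10-dimethyl-5-methylideneundeca-3,9-dienoate; 27 but-3-en-2-one
Product: 28 methyl 2-[(1R,6S)-6-acetyl-3-[(2R)-6-methylhept-5-en-2-yl]cyclohex-2-en-1-yl]acetate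
Conditions: protonated (R)-o-tolyl-oxazaborolidine from α,α-diphenylprolinol (Tf2NH, 20 mol %), CH2Cl2, −78 → −40 °C
Reagents that add atoms: none
Why: In this catalytic enantioselective Diels–Alder reaction the 1,3-disubstituted diene places the acetyl-bearing carbon next to C7′ (ortho/para rule), endo addition makes C7′ and C8′ cis, and the chiral Lewis acid, not the remote C4′ centre, selects the diene face (the antipodal catalyst is used if the sense of induction proves opposite).

Step 20
Reactants: 28 methyl 2-[(1R,6S)-6-acetyl-3-[(2R)-6-methylhept-5-en-2-yl]cyclohex-2-en-1-yl]acetate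
Product: 29 methyl 2-[(1R,6S)-6-acetoxy-3-[(2R)-6-methylhept-5-en-2-yl]cyclohex-2-en-1-yl]acetate
Conditions: Me3SiOOSiMe3, SnCl4 (cat.), trans-1,2-diaminocyclohexane (cat.), 4 Å MS, CH2Cl2, rt
Reagents that add atoms: bis(trimethylsilyl) peroxide, C[Si](C)(C)OO[Si](C)(C)C
Why: Baeyer–Villiger oxidation with a silyl peroxide and a Lewis acid does not epoxidise alkenes, and the secondary ring carbon migrates with retention, putting oxygen on C8′.

Step 21
Reactants: 29 methyl 2-[(1R,6S)-6-acetoxy-3-[(2R)-6-methylhept-5-en-2-yl]cyclohex-2-en-1-yl]acetate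
Product: 31 (3aR,7aS)-5-[(2R)-6-methylhept-5-en-2-yl]-3a,6,7,7a-tetrahydro-1-benzofuran-2(3H)-one, via hydroxy ester 30 (not isolated)
Conditions: K2CO3, MeOH, rt; then PPTS, CH2Cl2, rt
Reagents that add atoms: none
Why: Methanolysis of the acetate followed by lactonisation of the cis hydroxy ester gives the cis-fused γ-lactone.

Step 22
Reactants: 31 (3aR,7aS)-5-[(2R)-6-methylhept-5-en-2-yl]-3a,6,7,7a-tetrahydro-1-benzofuran-2(3H)-one
Product: 34 (3aS,7aS)-3-methylidene-5-[(2R)-6-methylhept-5-en-2-yl]-3a,6,7,7a-tetrahydro-1-benzofuran-2(3H)-one, via Mannich base 32 (not isolated), via ammonium iodide 33 (not isolated)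
Conditions: LiN(i-Pr)2, THF, −78 °C, CH2=NMe2 iodide; then MeI, MeOH, rt; then aq. NaHCO3, EtOAc
Reagents that add atoms: N,N-dimethylmethyleneiminium iodide, C=[N+](C)C.[I-]
Why: α-Methylenation of the lactone by Mannich aminomethylation of its enolate, N-methylation and Hofmann-type elimination is done here because no acetate or ketone is yet present.

Step 23
Reactants: 34 (3aS,7aS)-3-methylidene-5-[(2R)-6-methylhept-5-en-2-yl]-3a,6,7,7a-tetrahydro-1-benzofuran-2(3H)-one
Product: 36 (3aS,7aS)-5-[(2R)-5-hydroxypentan-2-yl]-3-methylidene-3a,6,7,7a-tetrahydro-1-benzofuran-2(3H)-one, via aldehyde 35 (not isolated)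
Conditions: O3 (to indicator end point), pyridine, CH2Cl2/MeOH, −78 °C; Me2S; then NaBH4, −78 °C
Reagents that add atoms: ozone, [O-][O+]=O
Why: Ozonolysis should cleave the most electron-rich and least hindered alkene (the side-chain isopropylidene) before the ring alkene and the electron-poor methylene lactone, and borohydride at −78 °C reduces the aldehyde faster than it attacks the methylene lactone.

Step 24
Reactants: 36 (3aS,7aS)-5-[(2R)-5-hydroxypentan-2-yl]-3-methylidene-3a,6,7,7a-tetrahydro-1-benzofuran-2(3H)-one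
Product: 37 (4R)-4-[(3aS,7aS)-3-methylidene-2-oxo-3a,6,7,7a-tetrahydro-1-benzofuran-5-yl]pentyl acetate
Conditions: Ac2O, pyridine, CH2Cl2, 0 °C
Reagents that add atoms: acetic anhydride, CC(=O)OC(C)=O
Why: Acylation of the primary alcohol installs the C1′ acetate of the target.

Step 25
Reactants: 37 (4R)-4-[(3aS,7aS)-3-methylidene-2-oxo-3a,6,7,7a-tetrahydro-1-benzofuran-5-yl]pentyl acetate
Product: 39 (4R)-4-[(3aS,7aS)-3-methylidene-2,6-dioxo-2,3,3a,6,7,7a-hexahydro-1-benzofuran-5-yl]pentyl acetate, via allylic alcohol 38 (not isolated)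
Conditions: SeO2 (cat.), t-BuOOH, CH2Cl2, rt; then Dess–Martin periodinane, NaHCO3, CH2Cl2
Reagents that add atoms: tert-butyl hydroperoxide, CC(C)(C)OO
Why: Selenium dioxide allylic oxidation (ene reaction then [2,3]-shift) should attack the CH2 on the more substituted alkene terminus (C10′) of the electron-rich ring alkene, and Dess–Martin oxidation of the crude alcohol gives the enone under non-basic conditions.

Step 26
Reactants: 39 (4R)-4-[(3aS,7aS)-3-methylidene-2,6-dioxo-2,3,3a,6,7,7a-hexahydro-1-benzofuran-5-yl]pentyl acetate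
Product: 40 (4R)-4-[(3aS,6R,7aS)-6-hydroxy-6-methyl-3-methylidene-2-oxo-3a,6,7,7a-tetrahydro-1-benzofuran-5-yl]pentyl acetate
Conditions: MeMgBr, CeCl3, THF, −78 °C
Reagents that add atoms: methylmagnesium bromide, C[Mg]Br
Why: Organocerium 1,2-addition to the enone is faster than addition to the lactone or acetate and suppresses enolisation and β-elimination of the lactone oxygen; methyl should enter on the convex face, anti to the cis-fused lactone, leaving the C10′ hydroxyl cis to O8′.

Step 27
Reactants: 21 2α-acetoxy-13-(dimethylamino)-7αH,8βH,10αH-guaia-1(5),3-dien-12,8-olide; 40 (4R)-4-[(3aS,6R,7aS)-6-hydroxy-6-methyl-3-methylidene-2-oxo-3a,6,7,7a-tetrahydro-1-benzofuran-5-yl]pentyl acetate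
Product: 41 13-(dimethylamino)-11,13-dihydro derivative of the target
Conditions: neat (or 2 M in toluene), BHT, 40 °C, dark
Reagents that add atoms: none
Why: In this thermal Diels–Alder reaction the cyclopentadiene (C1=C5–C4=C3) adds across C11′=C13′ with C13′ bonding to the more substituted C1, on the diene face syn to the C2 acetoxy group (the known syn-directing effect of 5-acyloxy groups in cyclopentadienes) and anti to the C10 methyl, on the convex face of the cis-fused lactone and with the lactone carbonyl endo, which sets the spiro centre C11′ and the bridgeheads C1 and C3.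

Step 28
Reactants: 41 13-(dimethylamino)-11,13-dihydro derivative of the target
Product: 43 CNP0257312.1, via ammonium iodide 42 (not isolated)
Conditions: MeI, MeOH, rt; then aq. NaHCO3, EtOAc, rt
Reagents that add atoms: none
Why: N-Methylation and Hofmann-type β-elimination of trimethylamine unmask the α-methylene lactone of the guaianolide half and erase the C11 epimer mixture.

**Compound list**

1 | 2-(furan-3-yl)acetic acid | OC(=O)Cc1ccoc1 | starting material
2 | methyl 2-(furan-3-yl)acetate | COC(=O)Cc1ccoc1 | intermediate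
3 | methyl 2-[5-(4,4,5,5-tetramethyl-1,3,2-dioxaborolan-2-yl)furan-3-yl]acetate | COC(=O)Cc1coc(B2OC(C)(C)C(C)(C)O2)c1 | intermediate
4 | (R)-2,2-dimethyl-1,3-dioxolane-4-carbaldehyde (D-glyceraldehyde acetonide) | O=C[C@H]1COC(C)(C)O1 | starting material
5 | ethyltriphenylphosphonium iodide | CC[P+](c1ccccc1)(c1ccccc1)c1ccccc1.[I-] | starting material
6 | (4S)-4-[(1Z)-2-iodoprop-1-en-1-yl]-2,2-dimethyl-1,3-dioxolane | I/C(C)=C\[C@H]1COC(C)(C)O1 | intermediate
7 | (2S,3Z)-4-iodopent-3-ene-1,2-diol | I/C(C)=C\[C@H](O)CO | intermediate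
8 | (2S,3Z)-1,2-bis(tert-butyldimethylsilyloxy)-4-iodopent-3-ene | I/C(C)=C\[C@H](O[Si](C)(C)C(C)(C)C)CO[Si](C)(C)C(C)(C)C | intermediate
9 | (2S,3Z)-2-(tert-butyldimethylsilyloxy)-4-iodopent-3-en-1-ol | I/C(C)=C\[C@H](O[Si](C)(C)C(C)(C)C)CO | intermediate
10 | (2S,3Z)-2-(tert-butyldimethylsilyloxy)-4-iodopent-3-enal | I/C(C)=C\[C@H](O[Si](C)(C)C(C)(C)C)C=O | intermediate
11 | (2-bromoprop-2-en-1-yl)trimethylsilane | C=C(Br)C[Si](C)(C)C | starting material
12 | (4S,5Z)-4-(tert-butyldimethylsilyloxy)-6-iodo-2-[(trimethylsilyl)methyl]hepta-1,5-dien-3-ol (C3 epimers) | I/C(C)=C\[C@H](O[Si](C)(C)C(C)(C)C)C(O)C(=C)C[Si](C)(C)C | intermediate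
13 | methyl 2-{5-[(2Z,4S)-4-(tert-butyldimethylsilyloxy)-5-hydroxy-6-[(trimethylsilyl)methyl]hepta-2,6-dien-2-yl]furan-3-yl}acetate (carbinol epimers) | COC(=O)Cc1coc(/C(C)=C\[C@H](O[Si](C)(C)C(C)(C)C)C(O)C(=C)C[Si](C)(C)C)c1 | intermediate
14 | allylic triflate of 13 (triflate on the carbinol carbon, the future C1) | COC(=O)Cc1coc(/C(C)=C\[C@H](O[Si](C)(C)C(C)(C)C)C(OS(=O)(=O)C(F)(F)F)C(=C)C[Si](C)(C)C)c1 | intermediate
15 | methyl 2β-(tert-butyldimethylsilyloxy)-5α,8α-epoxy-13-nor-1βH-guaia-3,6,10(14)-trien-12-oate (oxygen bridge trans to the silyloxy group) | COC(=O)CC1=C[C@@]23O[C@@H]1CC(=C)[C@@H]2[C@@H](O[Si](C)(C)C(C)(C)C)C=C3C | intermediate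
16 | methyl 2β-(tert-butyldimethylsilyloxy)-5α,8α-epoxy-13-nor-1βH,7αH,10αH-guai-3-en-12-oate | COC(=O)C[C@@H]1C[C@@]23O[C@@H]1C[C@@H](C)[C@@H]2[C@@H](O[Si](C)(C)C(C)(C)C)C=C3C | intermediate
17 | methyl 2β-(tert-butyldimethylsilyloxy)-13-(dimethylamino)-5α,8α-epoxy-1βH,7αH,10αH-guai-3-en-12-oate (C11 epimers) | COC(=O)C(CN(C)C)[C@@H]1C[C@@]23O[C@@H]1C[C@@H](C)[C@@H]2[C@@H](O[Si](C)(C)C(C)(C)C)C=C3C | intermediate
18 | methyl 13-(dimethylamino)-5α,8α-epoxy-2β-hydroxy-1βH,7αH,10αH-guai-3-en-12-oate (C11 epimers) | COC(=O)C(CN(C)C)[C@@H]1C[C@@]23O[C@@H]1C[C@@H](C)[C@@H]2[C@@H](O)C=C3C | intermediate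
19 | methyl 2α-acetoxy-13-(dimethylamino)-5α,8α-epoxy-1βH,7αH,10αH-guai-3-en-12-oate (C11 epimers) | COC(=O)C(CN(C)C)[C@@H]1C[C@@]23O[C@@H]1C[C@@H](C)[C@@H]2[C@H](OC(C)=O)C=C3C | intermediate
20 | methyl 2α-acetoxy-13-(dimethylamino)-8α-hydroxy-7αH,10αH-guaia-1(5),3-dien-12-oate (C11 epimers) | COC(=O)C(CN(C)C)[C@@H]1CC2=C([C@H](C)C[C@H]1O)[C@H](OC(C)=O)C=C2C | intermediate
21 | 2α-acetoxy-13-(dimethylamino)-7αH,8βH,10αH-guaia-1(5),3-dien-12,8-olide (trans-fused lactone, C11 epimers) | CN(C)CC1C(=O)O[C@@H]2C[C@@H](C)C3=C(C[C@@H]12)C(C)=C[C@H]3OC(C)=O | intermediate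
22 | (R)-citronellal, (3R)-3,7-dimethyloct-6-enal | O=CC[C@H](C)CCC=C(C)C | starting material
23 | (3R)-3,7-dimethyl-2-methylideneoct-6-enal | O=CC(=C)[C@H](C)CCC=C(C)C | intermediate
24 | (1E,4R)-1-iodo-4,8-dimethyl-3-methylidenenona-1,7-diene | I/C=C/C(=C)[C@H](C)CCC=C(C)C | intermediate
25 | methyl bromoacetate | COC(=O)CBr | starting material
26 | methyl (3E,6R)-6,10-dimethyl-5-methylideneundeca-3,9-dienoate | COC(=O)C/C=C/C(=C)[C@H](C)CCC=C(C)C | intermediate
27 | but-3-en-2-one (methyl vinyl ketone) | CC(=O)C=C | starting material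
28 | methyl 2-[(1R,6S)-6-acetyl-3-[(2R)-6-methylhept-5-en-2-yl]cyclohex-2-en-1-yl]acetate (cis) | COC(=O)C[C@@H]1C=C([C@H](C)CCC=C(C)C)CC[C@@H]1C(C)=O | intermediate
29 | methyl 2-[(1R,6S)-6-acetoxy-3-[(2R)-6-methylhept-5-en-2-yl]cyclohex-2-en-1-yl]acetate (cis) | COC(=O)C[C@@H]1C=C([C@H](C)CCC=C(C)C)CC[C@@H]1OC(C)=O | intermediate
30 | methyl 2-[(1R,6S)-6-hydroxy-3-[(2R)-6-methylhept-5-en-2-yl]cyclohex-2-en-1-yl]acetate | COC(=O)C[C@@H]1C=C([C@H](C)CCC=C(C)C)CC[C@@H]1O | intermediate
31 | (3aR,7aS)-5-[(2R)-6-methylhept-5-en-2-yl]-3a,6,7,7a-tetrahydro-1-benzofuran-2(3H)-one (cis-fused) | O=C1C[C@@H]2C=C([C@H](C)CCC=C(C)C)CC[C@@H]2O1 | intermediate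
32 | 3-[(dimethylamino)methyl] derivative of 31 (C3 epimers) | CN(C)CC1C(=O)O[C@H]2CCC([C@H](C)CCC=C(C)C)=C[C@@H]12 | intermediate
33 | N-methyl ammonium iodide of 32 | C[N+](C)(C)CC1C(=O)O[C@H]2CCC([C@H](C)CCC=C(C)C)=C[C@@H]12.[I-] | intermediate
34 | (3aS,7aS)-3-methylidene-5-[(2R)-6-methylhept-5-en-2-yl]-3a,6,7,7a-tetrahydro-1-benzofuran-2(3H)-one | C=C1C(=O)O[C@H]2CCC([C@H](C)CCC=C(C)C)=C[C@@H]12 | intermediate
35 | (4R)-4-[(3aS,7aS)-3-methylidene-2-oxo-3a,6,7,7a-tetrahydro-1-benzofuran-5-yl]pentanal | C=C1C(=O)O[C@H]2CCC([C@H](C)CCC=O)=C[C@@H]12 | intermediate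
36 | (3aS,7aS)-5-[(2R)-5-hydroxypentan-2-yl]-3-methylidene-3a,6,7,7a-tetrahydro-1-benzofuran-2(3H)-one | C=C1C(=O)O[C@H]2CCC([C@H](C)CCCO)=C[C@@H]12 | intermediate
37 | (4R)-4-[(3aS,7aS)-3-methylidene-2-oxo-3a,6,7,7a-tetrahydro-1-benzofuran-5-yl]pentyl acetate | C=C1C(=O)O[C@H]2CCC([C@H](C)CCCOC(C)=O)=C[C@@H]12 | intermediate
38 | 6-hydroxy derivative of 37 (allylic alcohol at C10′, epimers) | C=C1C(=O)O[C@H]2CC(O)C([C@H](C)CCCOC(C)=O)=C[C@@H]12 | intermediate
39 | (4R)-4-[(3aS,7aS)-3-methylidene-2,6-dioxo-2,3,3a,6,7,7a-hexahydro-1-benzofuran-5-yl]pentyl acetate | C=C1C(=O)O[C@H]2CC(=O)C([C@H](C)CCCOC(C)=O)=C[C@@H]12 | intermediate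
40 | (4R)-4-[(3aS,6R,7aS)-6-hydroxy-6-methyl-3-methylidene-2-oxo-3a,6,7,7a-tetrahydro-1-benzofuran-5-yl]pentyl acetate (hydroxyl cis to the lactone oxygen) | C=C1C(=O)O[C@H]2C[C@@](C)(O)C([C@H](C)CCCOC(C)=O)=C[C@@H]12 | intermediate
41 | 13-(dimethylamino)-11,13-dihydro derivative of the target (C11 epimers) | CN(C)CC1C(=O)O[C@@H]2C[C@@H](C)[C@]34C[C@]5(C(=O)O[C@H]6C[C@@](C)(O)C([C@H](C)CCCOC(C)=O)=C[C@H]65)[C@H](C(C)=C3C[C@@H]12)[C@H]4OC(C)=O | intermediate
42 | N-methyl ammonium iodide of 41 | C[N+](C)(C)CC1C(=O)O[C@@H]2C[C@@H](C)[C@]34C[C@]5(C(=O)O[C@H]6C[C@@](C)(O)C([C@H](C)CCCOC(C)=O)=C[C@H]65)[C@H](C(C)=C3C[C@@H]12)[C@H]4OC(C)=O.[I-] | intermediate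
43 | CNP0257312.1 | C=C1C(=O)O[C@@H]2C[C@@H](C)[C@]34C[C@]5(C(=O)O[C@H]6C[C@@](C)(O)C([C@H](C)CCCOC(C)=O)=C[C@H]65)[C@H](C(C)=C3C[C@@H]12)[C@H]4OC(C)=O | target

**Step count and risks**

Total step count: 28. Longest linear sequence: 15 steps (4 → 43 through steps 3–15, 27 and 28).

Steps most likely to fail:

Step 10 may fail through ionisation at the vinylogous furfuryl C2–O bond, or a 1,2-shift of the silyloxy group, before the furan captures the cation. The fallback replaces the weakly stabilised silylmethylallyl cation by a 2-alkoxyallyl cation. It sets out from aldehyde 10: addition of 1-ethoxyvinyllithium (ethyl vinyl ether, t-BuLi) should give (4S,5Z)-4-(tert-butyldimethylsilyloxy)-2-ethoxy-6-iodohepta-1,5-dien-3-ol F1. Suzuki coupling with 3 should give methyl 2-{5-[(2Z,4S)-4-(tert-butyldimethylsilyloxy)-6-ethoxy-5-hydroxyhepta-2,6-dien-2-yl]furan-3-yl}acetate F2. Ionisation with Tf2O and 2,6-lutidine, (4+3) cycloaddition of the ethoxyallyl cation and aqueous work-up should give methyl 2β-(tert-butyldimethylsilyloxy)-5α,8α-epoxy-10-oxo-13,14-dinor-1βH-guaia-3,6-dien-12-oate F3. Wittig methylenation with Ph3P=CH2 comes back to the route at 15.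

Step 11 may fail through over-reduction of the cyclopentene alkene, incomplete reduction of the hindered bridge alkene, or attack on the wrong face of the exocyclic methylene. The fallback tells the alkenes apart by mechanism and not by rate, which answers the first two of these; the facial selectivity at C10 stays an open risk. It sets out from 15: DBU should move the bridge double bond into conjugation to give methyl 2β-(tert-butyldimethylsilyloxy)-5α,8α-epoxy-13-nor-1βH-guaia-3,7(11),10(14)-trien-12-oate F4. Conjugate reduction with [(Ph3P)CuH]6, hydride entering C7 from the side of the oxygen bridge, should give methyl 2β-(tert-butyldimethylsilyloxy)-5α,8α-epoxy-13-nor-1βH,7αH-guaia-3,10(14)-dien-12-oate F5. Hydrogenation over RhCl(PPh3)3, which spares trisubstituted alkenes, should saturate the exocyclic methylene and come back to the route at 16.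

Step 15 may fail through loss of a proton from C6 or C2 instead of C1, capture of the allyl cation by the neighbouring acetate, or decomposition of the cyclopentadiene in acid. The fallback makes the diene from a stable precursor and traps it as it forms. It sets out from 19: TsOH in wet THF should open the bridge with capture of the cation by water at C3 and lactonisation, giving 2α-acetoxy-13-(dimethylamino)-3-hydroxy-1βH,7αH,8βH,10αH-guai-4-en-12,8-olide F6. Dehydration of this allylic alcohol with Burgess reagent in the presence of 40 should release the diene next to the dienophile, so that the route is rejoined directly at the Diels–Alder adduct 41.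

Further compounds
F1 | step 10 | (4S,5Z)-4-(tert-butyldimethylsilyloxy)-2-ethoxy-6-iodohepta-1,5-dien-3-ol | I/C(C)=C\[C@H](O[Si](C)(C)C(C)(C)C)C(O)C(=C)OCC
F2 | step 10 | methyl 2-{5-[(2Z,4S)-4-(tert-butyldimethylsilyloxy)-6-ethoxy-5-hydroxyhepta-2,6-dien-2-yl]furan-3-yl}acetate | COC(=O)Cc1coc(/C(C)=C\[C@H](O[Si](C)(C)C(C)(C)C)C(O)C(=C)OCC)c1
F3 | step 10 | methyl 2β-(tert-butyldimethylsilyloxy)-5α,8α-epoxy-10-oxo-13,14-dinor-1βH-guaia-3,6-dien-12-oate | COC(=O)CC1=C[C@@]23O[C@@H]1CC(=O)[C@@H]2[C@@H](O[Si](C)(C)C(C)(C)C)C=C3C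
F4 | step 11 | methyl 2β-(tert-butyldimethylsilyloxy)-5α,8α-epoxy-13-nor-1βH-guaia-3,7(11),10(14)-trien-12-oate | COC(=O)C=C1C[C@@]23O[C@@H]1CC(=C)[C@@H]2[C@@H](O[Si](C)(C)C(C)(C)C)C=C3C
F5 | step 11 | methyl 2β-(tert-butyldimethylsilyloxy)-5α,8α-epoxy-13-nor-1βH,7αH-guaia-3,10(14)-dien-12-oate | COC(=O)C[C@@H]1C[C@@]23O[C@@H]1CC(=C)[C@@H]2[C@@H](O[Si](C)(C)C(C)(C)C)C=C3C
F6 | step 15 | 2α-acetoxy-13-(dimethylamino)-3-hydroxy-1βH,7αH,8βH,10αH-guai-4-en-12,8-olide (C3 and C11 epimers) | CN(C)CC1C(=O)O[C@@H]2C[C@@H](C)[C@@H]3[C@H](OC(C)=O)C(O)C(C)=C3C[C@@H]12
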